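**Plan**

- Numbering: ring B is the tetralone ring with C1 (ketone), C2, C3 (CH bearing isopropenyl) and C4 (quaternary, methyl plus propanoic acid arm); it is fused through C4a/C8a to aromatic ring A (C5 OH, C6 OMe, C7 isopropyl, C8 OH).
- Retrosynthetic cuts, in order: C3–isopropenyl (conjugate addition to a C2=C3 enone), C4a–C4 (intramolecular Heck closure of ring B), C8a–C1 (arylmagnesium plus Weinreb amide), then C2–C3 and C4–arm (Johnson–Claisen rearrangement and Grignard addition).
- Enabling feature: C4 is a benzylic quaternary carbon of ring B, three carbons from the ketone carbon C1. Its three-carbon arm can start as the alkene left by β-hydride elimination while C3 is still an unsubstituted CH2, so no second alkene is present when ring B closes.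
- Forward order: ring A is dressed in six steps from 1,3-dimethoxybenzene and the E-alkenyl chain is made in three. The two are joined by acylation, ring B closes in the Heck step, and the arm alkene is hydrogenated before enone formation, isopropenyl transfer, arm oxidation and phenol release.
- Stereochemistry: C4 comes from BINAP on cationic palladium (enantioface selection of the E alkene). C3 comes from (S)-BINAP on rhodium: a catalyst-controlled isopropenyl transfer that reinforces the modest substrate preference for attack anti to the siloxypropyl arm (cis to the C4 methyl), so the step does not rest on a methyl-versus-chain bias alone.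

Key step: step 11

Remark on the chemistry: the sense of induction of BINAP in step 11 is not assigned in advance. That of (S)-BINAP in step 14 is assigned by analogy with simpler substrates; the mirror-image ligand would be used if the sense proved to be the reverse.

**Route**

Step 1
Reactants: 1 3-[(tert-butyldimethylsilyl)oxy]propanal; 2 isopropenylmagnesium bromide
Product: 3 rac-5-[(tert-butyldimethylsilyl)oxy]-2-methylpent-1-en-3-ol
Conditions: THF, −78 → 0 °C; then H2O
Reagents that add atoms: none
Why: Grignard 1,2-addition of an alkenylmagnesium halide to an unhindered aldehyde is fast at low temperature, and the racemic carbinol centre is of no consequence because it is erased in step 2.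

Step 2
Reactants: 3 rac-5-[(tert-butyldimethylsilyl)oxy]-2-methylpent-1-en-3-ol; 4 triethyl orthoacetate
Product: 6 ethyl (E)-7-[(tert-butyldimethylsilyl)oxy]-4-methylhept-4-enoate, via mixed ketene acetal 5 (not isolated)
Conditions: 4 (6 equiv), EtCO2H (cat.), 140 °C, EtOH distilled off
Reagents that add atoms: none
Why: Johnson–Claisen rearrangement; the chair [3,3] shift of the ketene acetal with the siloxyethyl group equatorial should give the E trisubstituted alkene with high selectivity and forms the C2–C3 bond.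

Step 3
Reactants: 6 ethyl (E)-7-[(tert-butyldimethylsilyl)oxy]-4-methylhept-4-enoate
Product: 7 (E)-7-[(tert-butyldimethylsilyl)oxy]-N-methoxy-N,4-dimethylhept-4-enamide
Conditions: MeNH(OMe)·HCl, iPrMgCl, THF, −20 → 0 °C
Reagents that add atoms: N,O-dimethylhydroxylamine hydrochloride, CNOC.Cl
Why: aminolysis of the ester by the chloromagnesium amide (Weinreb amide formation) is standard and leaves the silyl ether and the alkene untouched.

Step 4
Reactants: 8 1,3-dimethoxybenzene; 9 acetone
Product: 11 2-(2,6-dimethoxyphenyl)propan-2-ol, via 2,6-dimethoxyphenyllithium 10 (not isolated)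
Conditions: n-BuLi, THF, 0 °C → rt; then 9, −78 °C → rt; H2O
Reagents that add atoms: none
Why: directed ortho-lithiation occurs at the position flanked by both methoxy groups, and the aryllithium then undergoes 1,2-addition to acetone.

Step 5
Reactants: 11 2-(2,6-dimethoxyphenyl)propan-2-ol
Product: 12 1,3-dimethoxy-2-(propan-2-yl)benzene
Conditions: Et3SiH, CF3CO2H, CH2Cl2, 0 °C → rt
Reagents that add atoms: none
Why: ionic hydrogenation; the tertiary benzylic cation formed in acid is reduced by hydride transfer from the silane.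

Step 6
Reactants: 12 1,3-dimethoxy-2-(propan-2-yl)benzene
Product: 13 1,5-diiodo-2,4-dimethoxy-3-(propan-2-yl)benzene
Conditions: NIS (2.2 equiv), CF3CO2H (cat.), MeCN, rt
Reagents that add atoms: N-iodosuccinimide, O=C1CCC(=O)N1I
Why: electrophilic aromatic iodination; each iodine enters ortho to one methoxy group and para to the other, and these two symmetry-related sites are the only activated ones.

Step 7
Reactants: 13 1,5-diiodo-2,4-dimethoxy-3-(propan-2-yl)benzene
Product: 16 5-iodo-2,4-dimethoxy-3-(propan-2-yl)phenol, via arylmagnesium chloride 14 (not isolated), via dimethyl arylboronate 15 (not isolated)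
Conditions: iPrMgCl·LiCl (1.05 equiv), THF, −20 °C; B(OMe)3, −20 → 0 °C; then 30% H2O2, aq. NaOH, 0 °C
Reagents that add atoms: hydrogen peroxide, OO
Why: iodine–magnesium exchange should stop after one iodine because the first arylmagnesium deactivates the ring toward a second exchange, and borylation–oxidation (1,2-aryl shift from boron to oxygen) turns the C–Mg bond into C–OH.

Step 8
Reactants: 16 5-iodo-2,4-dimethoxy-3-(propan-2-yl)phenol
Product: 17 2-bromo-3-iodo-4,6-dimethoxy-5-(propan-2-yl)phenol
Conditions: NBS (1.0 equiv), CH2Cl2, −20 → 0 °C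
Reagents that add atoms: N-bromosuccinimide, O=C1CCC(=O)N1Br
Why: electrophilic aromatic bromination can only occur at the single free ring position, which is ortho to the activating hydroxyl group.

Step 9
Reactants: 17 2-bromo-3-iodo-4,6-dimethoxy-5-(propan-2-yl)phenol
Product: 18 1-(benzyloxy)-2-bromo-3-iodo-4,6-dimethoxy-5-(propan-2-yl)benzene
Conditions: BnBr, K2CO3, DMF, rt
Reagents that add atoms: benzyl bromide, BrCc1ccccc1
Why: Williamson etherification of the phenoxide; the benzyl group distinguishes the future C5 hydroxyl from the C6 methyl ether that must stay.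

Step 10
Reactants: 18 1-(benzyloxy)-2-bromo-3-iodo-4,6-dimethoxy-5-(propan-2-yl)benzene; 7 (E)-7-[(tert-butyldimethylsilyl)oxy]-N-methoxy-N,4-dimethylhept-4-enamide
Product: 20 (E)-1-[3-(benzyloxy)-2-bromo-4,6-dimethoxy-5-(propan-2-yl)phenyl]-7-[(tert-butyldimethylsilyl)oxy]-4-methylhept-4-en-1-one, via arylmagnesium chloride 19 (not isolated)
Conditions: iPrMgCl·LiCl, THF, −40 °C; then 7, −40 → 0 °C; H2O
Reagents that add atoms: none
Why: iodine exchanges far faster than bromine, the arylmagnesium flanked by OMe and Br should resist aryne formation below 0 °C, and its addition to the amide stops at the chelated tetrahedral adduct (Weinreb ketone synthesis).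

Step 11
Reactants: 20 (E)-1-[3-(benzyloxy)-2-bromo-4,6-dimethoxy-5-(propan-2-yl)phenyl]-7-[(tert-butyldimethylsilyl)oxy]-4-methylhept-4-en-1-one
Product: 21 (4R)-5-(benzyloxy)-4-{(E)-3-[(tert-butyldimethylsilyl)oxy]prop-1-en-1-yl}-6,8-dimethoxy-4-methyl-7-(propan-2-yl)-3,4-dihydronaphthalen-1(2H)-one
Conditions: Pd2(dba)3 (5 mol%), BINAP (12 mol%, the enantiomer that gives 4R), Ag3PO4 (2 equiv), DMA, 80–100 °C
Reagents that add atoms: none
Why: Zerovalent palladium inserts into the C–Br bond to give an arylpalladium bromide of divalent palladium, Ag3PO4 removes the bromide so that the E alkene binds a cationic BINAP complex, syn migratory insertion forms the C4a–C4 bond, and syn β-hydride elimination toward the CH2 next to CH2OSi releases the E allylic silyl ether while the phosphate takes up HBr and returns zerovalent palladium. The closest known reaction type is the enantioselective intramolecular Heck cyclisation of aryl halides onto trisubstituted alkenes that gives benzylic quaternary carbons under Pd/BINAP/silver-salt conditions. Ring B closes in the 6-exo-trig mode, the aryl group going to the methyl-bearing alkene carbon because the 7-endo alternative is strained and would place palladium on a fully substituted carbon. The new stereocentre C4 is controlled by the chiral diphosphine, which stays bound through both phosphorus atoms on the cationic pathway and so distinguishes the enantiofaces of the E alkene, which is why the single alkene geometry from step 2 matters. The step needs one reacting alkene and one direction of elimination, and the substrate secures both: C3 is still CH2 with no isopropenyl group present, and the quaternary C4 has no hydrogen to eliminate toward the ring. The ketone, silyl ether, benzyl ether and methyl ethers should be inert under these conditions.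

Step 12
Reactants: 21 (4R)-5-(benzyloxy)-4-{(E)-3-[(tert-butyldimethylsilyl)oxy]prop-1-en-1-yl}-6,8-dimethoxy-4-methyl-7-(propan-2-yl)-3,4-dihydronaphthalen-1(2H)-one
Product: 22 (4S)-5-(benzyloxy)-4-{3-[(tert-butyldimethylsilyl)oxy]propyl}-6,8-dimethoxy-4-methyl-7-(propan-2-yl)-3,4-dihydronaphthalen-1(2H)-one
Conditions: H2 (4 atm), RhCl(PPh3)3 (10 mol%), benzene/EtOH, 40 °C
Reagents that add atoms: none
Why: homogeneous catalytic hydrogenation with the rhodium phosphine complex should reduce the disubstituted alkene without hydrogenolysis of the benzyl ether or reduction of the aryl ketone (the descriptor at C4 changes only because the priorities change).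

Step 13
Reactants: 22 (4S)-5-(benzyloxy)-4-{3-[(tert-butyldimethylsilyl)oxy]propyl}-6,8-dimethoxy-4-methyl-7-(propan-2-yl)-3,4-dihydronaphthalen-1(2H)-one
Product: 24 (4S)-5-(benzyloxy)-4-{3-[(tert-butyldimethylsilyl)oxy]propyl}-6,8-dimethoxy-4-methyl-7-(propan-2-yl)naphthalen-1(4H)-one, via trimethylsilyl enol ether 23 (not isolated)
Conditions: LiN(iPr)2 (LDA), THF, −78 °C; Me3SiCl; then Pd(OAc)2 (1.1 equiv), MeCN, rt
Reagents that add atoms: none
Why: Saegusa–Ito oxidation; C2 is the only enolisable position, so the silyl enol ether is regiodefined, and palladation followed by β-hydride elimination installs the C2=C3 double bond while the quaternary C4 prevents tautomerisation to a naphthol.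

Step 14
Reactants: 24 (4S)-5-(benzyloxy)-4-{3-[(tert-butyldimethylsilyl)oxy]propyl}-6,8-dimethoxy-4-methyl-7-(propan-2-yl)naphthalen-1(4H)-one; 25 4,4,5,5-tetramethyl-2-(prop-1-en-2-yl)-1,3,2-dioxaborolane
Product: 26 (3S,4S)-5-(benzyloxy)-4-{3-[(tert-butyldimethylsilyl)oxy]propyl}-6,8-dimethoxy-4-methyl-7-(propan-2-yl)-3-(prop-1-en-2-yl)-3,4-dihydronaphthalen-1(2H)-one
Conditions: 25 (3 equiv), [Rh(OH)((S)-BINAP)]2 (5 mol%), KOH (20 mol%), 1,4-dioxane/H2O (10:1), 60 °C
Reagents that add atoms: none
Why: rhodium-catalysed asymmetric conjugate addition (Hayashi–Miyaura reaction); the isopropenylrhodium species should insert the enone on the face chosen by (S)-BINAP, which by analogy with 2-cyclohexenone is the face cis to the C4 methyl and is also the face left open by the siloxypropyl arm, so catalyst and substrate are matched, C3 is set S, and any adduct from residual minor enantiomer of 24 becomes a separable diastereomer.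

Step 15
Reactants: 26 (3S,4S)-5-(benzyloxy)-4-{3-[(tert-butyldimethylsilyl)oxy]propyl}-6,8-dimethoxy-4-methyl-7-(propan-2-yl)-3-(prop-1-en-2-yl)-3,4-dihydronaphthalen-1(2H)-one
Product: 27 (3S,4S)-5-(benzyloxy)-4-(3-hydroxypropyl)-6,8-dimethoxy-4-methyl-7-(propan-2-yl)-3-(prop-1-en-2-yl)-3,4-dihydronaphthalen-1(2H)-one
Conditions: Bu4NF, THF, 0 °C → rt
Reagents that add atoms: none
Why: fluoride-mediated desilylation of the primary silyl ether; neither stereocentre is epimerisable, since C3 is β to the ketone and C4 is quaternary.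

Step 16
Reactants: 27 (3S,4S)-5-(benzyloxy)-4-(3-hydroxypropyl)-6,8-dimethoxy-4-methyl-7-(propan-2-yl)-3-(prop-1-en-2-yl)-3,4-dihydronaphthalen-1(2H)-one
Product: 29 3-[(1S,2S)-8-(benzyloxy)-5,7-dimethoxy-1-methyl-4-oxo-6-(propan-2-yl)-2-(prop-1-en-2-yl)-1,2,3,4-tetrahydronaphthalen-1-yl]propanoic acid, via aldehyde 28 (not isolated)
Conditions: TEMPO (0.2 equiv), PhI(OAc)2 (2.5 equiv), MeCN/H2O (1:1), rt
Reagents that add atoms: water, O
Why: oxoammonium-mediated (TEMPO) oxidation in aqueous acetonitrile takes the primary alcohol through the aldehyde hydrate to the acid and should spare the alkene and ketone, and it is run while both phenols are still masked so that no hydroquinone is exposed to the oxidant.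

Step 17
Reactants: 29 3-[(1S,2S)-8-(benzyloxy)-5,7-dimethoxy-1-methyl-4-oxo-6-(propan-2-yl)-2-(prop-1-en-2-yl)-1,2,3,4-tetrahydronaphthalen-1-yl]propanoic acid
Product: 30 3-[(1S,2S)-5,8-dihydroxy-7-methoxy-1-methyl-4-oxo-6-(propan-2-yl)-2-(prop-1-en-2-yl)-1,2,3,4-tetrahydronaphthalen-1-yl]propanoic acid
Conditions: BCl3 (6 equiv), C6HMe5 (3 equiv), CH2Cl2, −78 → −20 °C; cold aq. NaHCO3, then pH 3, under argon
Reagents that add atoms: none
Why: Lewis-acid ether cleavage; BCl3 removes the benzyl group (the benzyl cation is trapped by pentamethylbenzene) and, through chelation to the C1 carbonyl, the peri methyl ether at C8, while the non-chelated C6 methyl ether should survive at low temperature.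

**Compound list**

1 | 3-[(tert-butyldimethylsilyl)oxy]propanal | CC(C)(C)[Si](C)(C)OCCC=O | starting material
2 | isopropenylmagnesium bromide | C=C(C)[Mg]Br | starting material
3 | rac-5-[(tert-butyldimethylsilyl)oxy]-2-methylpent-1-en-3-ol | C=C(C)C(O)CCO[Si](C)(C)C(C)(C)C | intermediate
4 | triethyl orthoacetate | CCOC(C)(OCC)OCC | starting material
5 | mixed ketene acetal, tert-butyl{[3-(1-ethoxyethenyloxy)-4-methylpent-4-en-1-yl]oxy}dimethylsilane (formed in the flask) | C=C(OCC)OC(CCO[Si](C)(C)C(C)(C)C)C(C)=C | intermediate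
6 | ethyl (E)-7-[(tert-butyldimethylsilyl)oxy]-4-methylhept-4-enoate | CCOC(=O)CC/C(C)=C/CCO[Si](C)(C)C(C)(C)C | intermediate
7 | (E)-7-[(tert-butyldimethylsilyl)oxy]-N-methoxy-N,4-dimethylhept-4-enamide | CON(C)C(=O)CC/C(C)=C/CCO[Si](C)(C)C(C)(C)C | intermediate
8 | 1,3-dimethoxybenzene | COc1cccc(OC)c1 | starting material
9 | acetone | CC(C)=O | starting material
10 | 2,6-dimethoxyphenyllithium (formed in the flask) | COc1cccc(OC)c1[Li] | intermediate
11 | 2-(2,6-dimethoxyphenyl)propan-2-ol | COc1cccc(OC)c1C(C)(C)O | intermediate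
12 | 1,3-dimethoxy-2-(propan-2-yl)benzene | COc1cccc(OC)c1C(C)C | intermediate
13 | 1,5-diiodo-2,4-dimethoxy-3-(propan-2-yl)benzene | COc1c(I)cc(I)c(OC)c1C(C)C | intermediate
14 | [5-iodo-2,4-dimethoxy-3-(propan-2-yl)phenyl]magnesium chloride (formed in the flask) | COc1c(I)cc([Mg]Cl)c(OC)c1C(C)C | intermediate
15 | dimethyl [5-iodo-2,4-dimethoxy-3-(propan-2-yl)phenyl]boronate (formed in the flask) | COc1c(I)cc(B(OC)OC)c(OC)c1C(C)C | intermediate
16 | 5-iodo-2,4-dimethoxy-3-(propan-2-yl)phenol | COc1c(I)cc(O)c(OC)c1C(C)C | intermediate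
17 | 2-bromo-3-iodo-4,6-dimethoxy-5-(propan-2-yl)phenol | COc1c(I)c(Br)c(O)c(OC)c1C(C)C | intermediate
18 | 1-(benzyloxy)-2-bromo-3-iodo-4,6-dimethoxy-5-(propan-2-yl)benzene | COc1c(I)c(Br)c(OCc2ccccc2)c(OC)c1C(C)C | intermediate
19 | [3-(benzyloxy)-2-bromo-4,6-dimethoxy-5-(propan-2-yl)phenyl]magnesium chloride (formed in the flask) | COc1c([Mg]Cl)c(Br)c(OCc2ccccc2)c(OC)c1C(C)C | intermediate
20 | (E)-1-[3-(benzyloxy)-2-bromo-4,6-dimethoxy-5-(propan-2-yl)phenyl]-7-[(tert-butyldimethylsilyl)oxy]-4-methylhept-4-en-1-one | CC(C)(C)[Si](C)(C)OCC/C=C(\C)CCC(=O)c1c(OC)c(C(C)C)c(OC)c(OCc2ccccc2)c1Br | intermediate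
21 | (4R)-5-(benzyloxy)-4-{(E)-3-[(tert-butyldimethylsilyl)oxy]prop-1-en-1-yl}-6,8-dimethoxy-4-methyl-7-(propan-2-yl)-3,4-dihydronaphthalen-1(2H)-one | C1CC(=O)c2c(OC)c(C(C)C)c(OC)c(OCc3ccccc3)c2[C@@]1(C)/C=C/CO[Si](C)(C)C(C)(C)C | intermediate
22 | (4S)-5-(benzyloxy)-4-{3-[(tert-butyldimethylsilyl)oxy]propyl}-6,8-dimethoxy-4-methyl-7-(propan-2-yl)-3,4-dihydronaphthalen-1(2H)-one | C1CC(=O)c2c(OC)c(C(C)C)c(OC)c(OCc3ccccc3)c2[C@@]1(C)CCCO[Si](C)(C)C(C)(C)C | intermediate
23 | {[(4S)-5-(benzyloxy)-4-{3-[(tert-butyldimethylsilyl)oxy]propyl}-6,8-dimethoxy-4-methyl-7-(propan-2-yl)-3,4-dihydronaphthalen-1-yl]oxy}trimethylsilane (formed in the flask) | C1C=C(O[Si](C)(C)C)c2c(OC)c(C(C)C)c(OC)c(OCc3ccccc3)c2[C@@]1(C)CCCO[Si](C)(C)C(C)(C)C | intermediate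
24 | (4S)-5-(benzyloxy)-4-{3-[(tert-butyldimethylsilyl)oxy]propyl}-6,8-dimethoxy-4-methyl-7-(propan-2-yl)naphthalen-1(4H)-one | C1=CC(=O)c2c(OC)c(C(C)C)c(OC)c(OCc3ccccc3)c2[C@@]1(C)CCCO[Si](C)(C)C(C)(C)C | intermediate
25 | 4,4,5,5-tetramethyl-2-(prop-1-en-2-yl)-1,3,2-dioxaborolane | C=C(C)B1OC(C)(C)C(C)(C)O1 | starting material
26 | (3S,4S)-5-(benzyloxy)-4-{3-[(tert-butyldimethylsilyl)oxy]propyl}-6,8-dimethoxy-4-methyl-7-(propan-2-yl)-3-(prop-1-en-2-yl)-3,4-dihydronaphthalen-1(2H)-one | C=C(C)[C@@H]1CC(=O)c2c(OC)c(C(C)C)c(OC)c(OCc3ccccc3)c2[C@@]1(C)CCCO[Si](C)(C)C(C)(C)C | intermediate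
27 | (3S,4S)-5-(benzyloxy)-4-(3-hydroxypropyl)-6,8-dimethoxy-4-methyl-7-(propan-2-yl)-3-(prop-1-en-2-yl)-3,4-dihydronaphthalen-1(2H)-one | C=C(C)[C@@H]1CC(=O)c2c(OC)c(C(C)C)c(OC)c(OCc3ccccc3)c2[C@@]1(C)CCCO | intermediate
28 | 3-[(1S,2S)-8-(benzyloxy)-5,7-dimethoxy-1-methyl-4-oxo-6-(propan-2-yl)-2-(prop-1-en-2-yl)-1,2,3,4-tetrahydronaphthalen-1-yl]propanal (formed in the flask) | C=C(C)[C@@H]1CC(=O)c2c(OC)c(C(C)C)c(OC)c(OCc3ccccc3)c2[C@@]1(C)CCC=O | intermediate
29 | 3-[(1S,2S)-8-(benzyloxy)-5,7-dimethoxy-1-methyl-4-oxo-6-(propan-2-yl)-2-(prop-1-en-2-yl)-1,2,3,4-tetrahydronaphthalen-1-yl]propanoic acid | C=C(C)[C@@H]1CC(=O)c2c(OC)c(C(C)C)c(OC)c(OCc3ccccc3)c2[C@@]1(C)CCC(=O)O | intermediate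
30 | 3-[(1S,2S)-5,8-dihydroxy-7-methoxy-1-methyl-4-oxo-6-(propan-2-yl)-2-(prop-1-en-2-yl)-1,2,3,4-tetrahydronaphthalen-1-yl]propanoic acid (CNP0249049.1) | C=C(C)[C@@H]1CC(=O)c2c(O)c(C(C)C)c(OC)c(O)c2[C@@]1(C)CCC(=O)O | target

**Step count and risks**

Total step count: 17. Longest linear sequence: 14 steps (steps 4 to 17, from 1,3-dimethoxybenzene 8); the chain branch (steps 1 to 3) joins at step 10.

Steps most likely to fail:

1. Step 11. Oxidative addition into the C–Br bond, which is flanked by the benzyloxy group and the acyl carbon, may be slow, and discrimination between the enantiofaces of the E alkene may be incomplete. Partial migration of the new double bond along the arm toward the silyl enol ether would not matter, since step 12 saturates the arm. The fallback sets out from 20. A copper-catalysed aromatic Finkelstein exchange (CuI, NaI, trans-N,N'-dimethylcyclohexane-1,2-diamine, 1,4-dioxane, 110 °C) should give the aryl iodide (E)-1-[3-(benzyloxy)-2-iodo-4,6-dimethoxy-5-(propan-2-yl)phenyl]-7-[(tert-butyldimethylsilyl)oxy]-4-methylhept-4-en-1-one F1. Its weaker carbon–halogen bond should let the same cyclisation (Pd2(dba)3, BINAP of the sense that gives 21, Ag3PO4, DMA) run at lower temperature, where enantioface selection is expected to be better. The sequence rejoins the route at 21.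

2. Step 14. Insertion of the enone, whose β-carbon C3 sits next to the quaternary C4, may be slower than protodeboronation of the alkenylboron reagent, or the facial preference of the catalyst may oppose that of the substrate. The fallback sets out from 24 and uses stoichiometric organocopper chemistry. Isopropenylmagnesium bromide 2 with CuBr·SMe2 and Me3SiCl in THF at −78 °C should add anti to the siloxypropyl arm (substrate control, with chromatographic removal of the C3 epimer) and give the trimethylsilyl enol ether {[(3S,4S)-5-(benzyloxy)-4-{3-[(tert-butyldimethylsilyl)oxy]propyl}-6,8-dimethoxy-4-methyl-7-(propan-2-yl)-3-(prop-1-en-2-yl)-3,4-dihydronaphthalen-1-yl]oxy}trimethylsilane F2. Methanolysis with K2CO3 in MeOH then rejoins the route at 26.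

3. Step 17. Hydrogen chloride released from the carboxylic acid and BCl3 may add to the isopropenyl group or trigger its cyclisation onto the freed C5 phenol oxygen, and prolonged exposure may also cleave the C6 methyl ether. The fallback sets out from 29 and avoids Lewis acid altogether. Oxidative dealkylation with (NH4)2Ce(NO3)6 in MeCN/H2O at 0 °C should convert the para-related C5 benzyl ether and C8 methyl ether into the quinone 3-[(1S,2S)-7-methoxy-1-methyl-4,5,8-trioxo-6-(propan-2-yl)-2-(prop-1-en-2-yl)-1,2,3,4,5,8-hexahydronaphthalen-1-yl]propanoic acid F3, with the C6 methyl ether retained. Reduction with aqueous Na2S2O4 should then return the hydroquinone, which is the target 30.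

Further compounds
F1 | step 11 | (E)-1-[3-(benzyloxy)-2-iodo-4,6-dimethoxy-5-(propan-2-yl)phenyl]-7-[(tert-butyldimethylsilyl)oxy]-4-methylhept-4-en-1-one | CC(C)(C)[Si](C)(C)OCC/C=C(\C)CCC(=O)c1c(OC)c(C(C)C)c(OC)c(OCc2ccccc2)c1I
F2 | step 14 | {[(3S,4S)-5-(benzyloxy)-4-{3-[(tert-butyldimethylsilyl)oxy]propyl}-6,8-dimethoxy-4-methyl-7-(propan-2-yl)-3-(prop-1-en-2-yl)-3,4-dihydronaphthalen-1-yl]oxy}trimethylsilane | C=C(C)[C@@H]1C=C(O[Si](C)(C)C)c2c(OC)c(C(C)C)c(OC)c(OCc3ccccc3)c2[C@@]1(C)CCCO[Si](C)(C)C(C)(C)C
F3 | step 17 | 3-[(1S,2S)-7-methoxy-1-methyl-4,5,8-trioxo-6-(propan-2-yl)-2-(prop-1-en-2-yl)-1,2,3,4,5,8-hexahydronaphthalen-1-yl]propanoic acid | C=C(C)[C@@H]1CC(=O)C2=C(C(=O)C(OC)=C(C(C)C)C2=O)[C@@]1(C)CCC(=O)O
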